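Retrosynthesis: the acetate, the C13=C14 alkene (olefination of a C13 methyl ketone, itself from a terminal alkene), the C4–CH3 bond, the C8–CH3 group (via C8=CH2 from a C8 ketone) and the C9–CH3 bond are cut in turn. Ring B is then cut at C9=C10 (aldol) and C5–C6 (Michael), leaving methyl 3-oxocyclohex-1-ene-1-carboxylate (ring A) and octa-1,7-dien-3-one (C6–C9, C11–C13, C16).
Forward: ring A is bought; ring B is closed last, in one flask, from three components (enone ester, a silane hydride, the dienone). The methyl groups C20, C17 and C18 are then added in that order and the chain end is finished.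
Feature used: the ester-bearing carbon C4 of ring A is β to C10, so a C4=C5–C10=O enone gives on 1,4-reduction an enolate fixed at C5, the atom ring B grows from. In ring B the C1=C10 alkene is β,γ to C8 and C9 is quaternary, which is the retron of an aldol enone (C8=O, C9=C10) followed by deconjugative alkylation at C9.
Stereochemistry: a chiral copper hydride sets C4; C4 relays to C5 (trans); C5 controls C9 (the methyl enters last and axially, on the face of H5); C9 controls C8 (hydrogenation anti to C20); C5 controls the final C4 (enolate methylation trans to C6). The E alkene comes from the olefination.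

Key step: step 3

Locants are those of the target skeleton: ring A = C1–C5 and C10, ring B = C5–C10, C17 on C8, C18 (methyl) and C19 (ester carbon) on C4, C20 on C9, chain C11–C15 with C16 on C13; α is the face of H5.
Assumption: (R)-DTBM-SEGPHOS is taken as the ligand enantiomer that gives the (1R)-configured enol silane 7; if the sense of induction is the opposite, the (S)-ligand is used.
Assumption: octa-1,7-dien-3-one is not taken as a catalogue compound and is made in steps 1 and 2.

Step 1
Reactants: 1 5-bromopent-1-ene; 2 acrolein (prop-2-enal)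
Product: 4 octa-1,7-dien-3-ol (racemic), via pent-4-en-1-ylmagnesium bromide 3 (not isolated)
Conditions: Mg, THF, 25–40 °C; then 2, THF, −78 °C; 1 M HCl quench
Reagents that add atoms: none
Why: Grignard formation and 1,2-addition to acrolein at low temperature (Grignard addition) should give the allylic alcohol, whose stereocentre is removed in step 2, so the racemate serves.

Step 2
Reactants: 4 octa-1,7-dien-3-ol
Product: 5 octa-1,7-dien-3-one
Conditions: Dess–Martin periodinane, CH2Cl2, 0 → 25 °C; used at once
Reagents that add atoms: none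
Why: Dess–Martin oxidation of a secondary allylic alcohol is mild and non-basic, so the polymerisable vinyl ketone should form without conjugate addition or alkene migration.

Step 3
Reactants: 6 methyl 3-oxocyclohex-1-ene-1-carboxylate; 5 octa-1,7-dien-3-one
Product: 9 methyl (1R,8aS)-5-(but-3-en-1-yl)-6-oxo-1,2,3,4,6,7,8,8a-octahydronaphthalene-1-carboxylate, via enol silane 7 (not isolated), via diketone 8 (not isolated)
Conditions: Cu(OAc)2·H2O (3 mol%), (R)-DTBM-SEGPHOS (3 mol%), Me2PhSiH, toluene, 0 °C; then 5, Sc(OTf)3 (10 mol%), CH2Cl2, −78 → −40 °C; then TsOH·H2O (20 mol%), toluene, 80 °C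
Reagents that add atoms: none
Why: The ligated copper hydride adds hydride to C4 of the C4=C5–C10=O enone (the ketone, not the ester, is the acceptor) and σ-bond metathesis with the silane frees enol silane 7 with its double bond fixed at C5=C10; Sc(OTf)3-catalysed Mukaiyama–Michael addition then joins C5 to C6 of dienone 5 to give 1,5-diketone 8, and acid-catalysed aldol cyclodehydration of the C9 enol onto the C10 carbonyl closes ring B. The closest known reaction types are the tandem asymmetric copper hydride conjugate reduction/enolate trapping of β-substituted cycloalkenones and the Mukaiyama–Michael form of the Robinson annulation. Ring B closes in the 6-(enolendo)-exo-trig mode and dehydration gives the tetrasubstituted C9=C10 enone, whereas the alternative C1-to-C8 aldol would need a bridgehead alkene and stays reversible. C4 is set by the chiral ligand (R); C5 is set by the substrate, C6 entering anti to the C4 ester and the ketone-α centre equilibrating under the acid to the trans-diequatorial (4R,5S) arrangement, while the C4 ester is not enolised by acid. The step needs 1,4- over 1,2-reduction, attack at C5 and not C1, and a single Michael addition; the bulky bisphosphine copper hydride, the regiodefined enol silane and the low-temperature Lewis-acid protocol should secure these.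

Step 4
Reactants: 9 methyl (1R,8aS)-5-(but-3-en-1-yl)-6-oxo-1,2,3,4,6,7,8,8a-octahydronaphthalene-1-carboxylate
Product: 11 methyl (1R,5R,8aS)-5-(but-3-en-1-yl)-5-methyl-6-oxo-1,2,3,5,6,7,8,8a-octahydronaphthalene-1-carboxylate, via potassium dienolate 10 (not isolated)
Conditions: KOtBu (1.1 equiv), tBuOH–THF, 0 °C; then MeI, 0 °C
Reagents that add atoms: iodomethane, CI
Why: tert-Butoxide should give the thermodynamic heteroannular dienolate (γ-deprotonation at C1 and not at the ring-fusion C5, as in the 4-en-3-one steroid series) and methyl iodide alkylates its α-carbon C9 (deconjugative alkylation), moving the alkene to C1=C10; ring B of the dienolate is a sofa with C6 as the flap and the electrophile enters anti to the flap, on the face of the pseudoaxial H5, so that C20 ends axial and cis to H5 and the butenyl chain equatorial.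

Step 5
Reactants: 11 methyl (1R,5R,8aS)-5-(but-3-en-1-yl)-5-methyl-6-oxo-1,2,3,5,6,7,8,8a-octahydronaphthalene-1-carboxylate
Product: 12 methyl (1R,5S,8aS)-5-(but-3-en-1-yl)-5-methyl-6-methylidene-1,2,3,5,6,7,8,8a-octahydronaphthalene-1-carboxylate
Conditions: Ph3PCH3Br, KOtBu, toluene, 90 °C
Reagents that add atoms: methyltriphenylphosphonium bromide, C[P+](c1ccccc1)(c1ccccc1)c1ccccc1.[Br-]
Why: Wittig methylenation with the salt-free ylide at raised temperature is the usual way to convert a hindered ketone next to a quaternary carbon into the exocyclic alkene, and the ester and both alkenes should be inert.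

Step 6
Reactants: 12 methyl (1R,5S,8aS)-5-(but-3-en-1-yl)-5-methyl-6-methylidene-1,2,3,5,6,7,8,8a-octahydronaphthalene-1-carboxylate
Product: 14 methyl (1S,5S,8aR)-5-(but-3-en-1-yl)-1,5-dimethyl-6-methylidene-1,2,3,5,6,7,8,8a-octahydronaphthalene-1-carboxylate, via lithium ester enolate 13 (not isolated)
Conditions: LDA (1.3 equiv), THF, −78 °C; then MeI, DMPU, −78 → −20 °C
Reagents that add atoms: iodomethane, CI
Why: With no ketone left to compete, the lithium ester enolate should be methylated on the α face, trans to the C5–C6 bond of ring B, which turns pseudoaxial to avoid allylic strain with the enolate and shields the β face (alkylation of a 2-substituted cyclohexanecarboxylate enolate); this re-makes C4 with the methyl cis to H5 and the ester β, the relay configuration at C4 being erased.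

Step 7
Reactants: 14 methyl (1S,5S,8aR)-5-(but-3-en-1-yl)-1,5-dimethyl-6-methylidene-1,2,3,5,6,7,8,8a-octahydronaphthalene-1-carboxylate
Product: 15 methyl (1S,5S,8aR)-1,5-dimethyl-6-methylidene-5-(3-oxobutyl)-1,2,3,5,6,7,8,8a-octahydronaphthalene-1-carboxylate
Conditions: PdCl2 (10 mol%), CuCl (20 mol%), O2 (1 atm), DMF–H2O 7:1, 25 °C
Reagents that add atoms: water, O
Why: Tsuji–Wacker oxidation is selective for the monosubstituted terminal alkene and gives the methyl ketone, while the 1,1-disubstituted C8=C17 and the trisubstituted C1=C10 alkenes should not be oxidised.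

Step 8
Reactants: 15 methyl (1S,5S,8aR)-1,5-dimethyl-6-methylidene-5-(3-oxobutyl)-1,2,3,5,6,7,8,8a-octahydronaphthalene-1-carboxylate
Product: 16 methyl (1S,5S,6R,8aR)-1,5,6-trimethyl-5-(3-oxobutyl)-1,2,3,5,6,7,8,8a-octahydronaphthalene-1-carboxylate
Conditions: H2 (1 atm), PtO2, EtOAc, 25 °C
Reagents that add atoms: none
Why: Heterogeneous hydrogenation should reduce the exocyclic 1,1-disubstituted alkene and leave the hindered trisubstituted C1=C10 alkene next to the quaternary C9; hydrogen is delivered to the β face, opposite the axial C20 methyl, so C17 becomes equatorial and cis to C20 (8R).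

Step 9
Reactants: 16 methyl (1S,5S,6R,8aR)-1,5,6-trimethyl-5-(3-oxobutyl)-1,2,3,5,6,7,8,8a-octahydronaphthalene-1-carboxylate
Product: 17 methyl (1S,5S,6R,8aR)-5-[(3E)-5-ethoxy-3-methyl-5-oxopent-3-en-1-yl]-1,5,6-trimethyl-1,2,3,5,6,7,8,8a-octahydronaphthalene-1-carboxylate
Conditions: triethyl phosphonoacetate, NaH, THF, 0 → 50 °C; chromatographic removal of the Z isomer
Reagents that add atoms: triethyl phosphonoacetate, CCOC(=O)CP(=O)(OCC)OCC
Why: Horner–Wadsworth–Emmons olefination of the methyl ketone should give the trisubstituted enoate with the E isomer predominating (ester trans to the larger C12 chain), and the hindered C4 ester does not take part.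

Step 10
Reactants: 17 methyl (1S,5S,6R,8aR)-5-[(3E)-5-ethoxy-3-methyl-5-oxopent-3-en-1-yl]-1,5,6-trimethyl-1,2,3,5,6,7,8,8a-octahydronaphthalene-1-carboxylate
Product: 18 methyl (1S,5S,6R,8aR)-5-[(3E)-5-hydroxy-3-methylpent-3-en-1-yl]-1,5,6-trimethyl-1,2,3,5,6,7,8,8a-octahydronaphthalene-1-carboxylate
Conditions: DIBAL-H (2.2 equiv), CH2Cl2, −78 °C; Rochelle salt work-up
Reagents that add atoms: none
Why: DIBAL-H at low temperature should reduce the unhindered conjugated ethyl ester to the allylic alcohol by 1,2-addition, while the axial methyl ester on the quaternary C4 reacts much more slowly.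

Step 11
Reactants: 18 methyl (1S,5S,6R,8aR)-5-[(3E)-5-hydroxy-3-methylpent-3-en-1-yl]-1,5,6-trimethyl-1,2,3,5,6,7,8,8a-octahydronaphthalene-1-carboxylate
Product: 19 methyl (1S,5S,6R,8aR)-5-[(3E)-5-acetoxy-3-methylpent-3-en-1-yl]-1,5,6-trimethyl-1,2,3,5,6,7,8,8a-octahydronaphthalene-1-carboxylate (CNP0209995.1)
Conditions: Ac2O, pyridine, DMAP (cat.), CH2Cl2, 25 °C
Reagents that add atoms: acetic anhydride, CC(=O)OC(C)=O
Why: DMAP-catalysed acetylation of the primary allylic alcohol should give the target without touching any stereocentre.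

Compound list
1 | 5-bromopent-1-ene | C=CCCCBr | starting material
2 | acrolein (prop-2-enal) | C=CC=O | starting material
3 | pent-4-en-1-ylmagnesium bromide | C=CCCC[Mg]Br | intermediate
4 | octa-1,7-dien-3-ol (racemic) | C=CCCCC(O)C=C | intermediate
5 | octa-1,7-dien-3-one | C=CCCCC(=O)C=C | intermediate
6 | methyl 3-oxocyclohex-1-ene-1-carboxylate | COC(=O)C1=CC(=O)CCC1 | starting material
7 | methyl (1R)-3-{[dimethyl(phenyl)silyl]oxy}cyclohex-2-ene-1-carboxylate | COC(=O)[C@@H]1CCCC(O[Si](C)(C)c2ccccc2)=C1 | intermediate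
8 | methyl (1R,2S)-3-oxo-2-(3-oxooct-7-en-1-yl)cyclohexane-1-carboxylate | COC(=O)[C@@H]1CCCC(=O)[C@H]1CCC(=O)CCCC=C | intermediate
9 | methyl (1R,8aS)-5-(but-3-en-1-yl)-6-oxo-1,2,3,4,6,7,8,8a-octahydronaphthalene-1-carboxylate | COC(=O)[C@@H]1CCCC2=C(CCC=C)C(=O)CC[C@@H]12 | intermediate
10 | potassium dienolate of 9 (oxygen on C8, double bonds C8=C9 and C10=C1) | COC(=O)[C@@H]1CCC=C2[C@H]1CCC([O-])=C2CCC=C.[K+] | intermediate
11 | methyl (1R,5R,8aS)-5-(but-3-en-1-yl)-5-methyl-6-oxo-1,2,3,5,6,7,8,8a-octahydronaphthalene-1-carboxylate | COC(=O)[C@@H]1CCC=C2[C@H]1CCC(=O)[C@]2(C)CCC=C | intermediate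
12 | methyl (1R,5S,8aS)-5-(but-3-en-1-yl)-5-methyl-6-methylidene-1,2,3,5,6,7,8,8a-octahydronaphthalene-1-carboxylate | COC(=O)[C@@H]1CCC=C2[C@H]1CCC(=C)[C@]2(C)CCC=C | intermediate
13 | lithium ester enolate of 12 (C4=C19 ketene acetal oxide) | COC([O-])=C1CCC=C2[C@H]1CCC(=C)[C@]2(C)CCC=C.[Li+] | intermediate
14 | methyl (1S,5S,8aR)-5-(but-3-en-1-yl)-1,5-dimethyl-6-methylidene-1,2,3,5,6,7,8,8a-octahydronaphthalene-1-carboxylate | COC(=O)[C@@]1(C)CCC=C2[C@H]1CCC(=C)[C@]2(C)CCC=C | intermediate
15 | methyl (1S,5S,8aR)-1,5-dimethyl-6-methylidene-5-(3-oxobutyl)-1,2,3,5,6,7,8,8a-octahydronaphthalene-1-carboxylate | COC(=O)[C@@]1(C)CCC=C2[C@H]1CCC(=C)[C@]2(C)CCC(C)=O | intermediate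
16 | methyl (1S,5S,6R,8aR)-1,5,6-trimethyl-5-(3-oxobutyl)-1,2,3,5,6,7,8,8a-octahydronaphthalene-1-carboxylate | COC(=O)[C@@]1(C)CCC=C2[C@H]1CC[C@@H](C)[C@]2(C)CCC(C)=O | intermediate
17 | methyl (1S,5S,6R,8aR)-5-[(3E)-5-ethoxy-3-methyl-5-oxopent-3-en-1-yl]-1,5,6-trimethyl-1,2,3,5,6,7,8,8a-octahydronaphthalene-1-carboxylate | COC(=O)[C@@]1(C)CCC=C2[C@H]1CC[C@@H](C)[C@]2(C)CC/C(C)=C/C(=O)OCC | intermediate
18 | methyl (1S,5S,6R,8aR)-5-[(3E)-5-hydroxy-3-methylpent-3-en-1-yl]-1,5,6-trimethyl-1,2,3,5,6,7,8,8a-octahydronaphthalene-1-carboxylate | COC(=O)[C@@]1(C)CCC=C2[C@H]1CC[C@@H](C)[C@]2(C)CC/C(C)=C/CO | intermediate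
19 | methyl (1S,5S,6R,8aR)-5-[(3E)-5-acetoxy-3-methylpent-3-en-1-yl]-1,5,6-trimethyl-1,2,3,5,6,7,8,8a-octahydronaphthalene-1-carboxylate | COC(=O)[C@@]1(C)CCC=C2[C@H]1CC[C@@H](C)[C@]2(C)CC/C(C)=C/COC(C)=O | target

Total step count: 11. Longest linear sequence: 11 steps (1 → 19); 9 steps from 6.

Steps most likely to fail

Step 3. What may go wrong: incomplete enantiofacial discrimination by the copper hydride at a β-carbon that bears an ester, and erosion of the C4 centre by enolisation of the doubly activated C4–H of the enol silane. Fallback, from 6 and back at 9: the sequence is run without a chiral ligand, using hexameric triphenylphosphine copper hydride [(Ph3P)CuH]6 and Me2PhSiH. This gives 7 together with its enantiomer, methyl (1S)-3-{[dimethyl(phenyl)silyl]oxy}cyclohex-2-ene-1-carboxylate F1. The same Michael addition and cyclodehydration then give 8 with the enantiomeric diketone F2, and 9 with the enantiomeric enone F3. Enone 9 is separated from F3 by preparative chromatography on a chiral stationary phase and enters step 4.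

Step 4. What may go wrong: methylation on oxygen or at C7, a second methylation, attack on the wrong face of C9, and loss of configuration at C5 through the minor C5-dienolate. Fallback, from 9 and back at 11: TBSOTf and Et3N (CH2Cl2, 0 °C) convert 9 into the thermodynamic silyl dienol ether F4 (silyloxy on C8, double bonds C8=C9 and C10=C1). Et2Zn and CH2I2 cyclopropanate its electron-rich C8=C9 bond from the α face, anti to the C6 flap, to give the siloxycyclopropane F5. TBAF then opens the cyclopropanolate at the primary carbon and gives 11, the carbenoid carbon becoming C20.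

Step 9. What may go wrong: poor E/Z control in the olefination of a methyl ketone, and sluggish reaction. Fallback, from 16 and back at 17: kinetic enolisation of the methyl ketone with LDA (−78 °C) and O-phosphorylation with diethyl chlorophosphate give the enol phosphate F6. Elimination with further LDA gives the terminal alkyne F7. Zirconium-catalysed methylalumination (Me3Al, Cp2ZrCl2 cat., CH2Cl2) gives the (E)-alkenylalane F8 by syn addition, and ethyl chloroformate converts it with retention into 17.

Further compounds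
F1 | step 3 | methyl (1S)-3-{[dimethyl(phenyl)silyl]oxy}cyclohex-2-ene-1-carboxylate (enantiomer of 7) | COC(=O)[C@H]1CCCC(O[Si](C)(C)c2ccccc2)=C1
F2 | step 3 | methyl (1S,2R)-3-oxo-2-(3-oxooct-7-en-1-yl)cyclohexane-1-carboxylate (enantiomer of 8) | COC(=O)[C@H]1CCCC(=O)[C@@H]1CCC(=O)CCCC=C
F3 | step 3 | methyl (1S,8aR)-5-(but-3-en-1-yl)-6-oxo-1,2,3,4,6,7,8,8a-octahydronaphthalene-1-carboxylate (enantiomer of 9) | COC(=O)[C@H]1CCCC2=C(CCC=C)C(=O)CC[C@H]12
F4 | step 4 | methyl (1R,8aS)-5-(but-3-en-1-yl)-6-{[tert-butyl(dimethyl)silyl]oxy}-1,2,3,7,8,8a-hexahydronaphthalene-1-carboxylate | COC(=O)[C@@H]1CCC=C2[C@H]1CCC(O[Si](C)(C)C(C)(C)C)=C2CCC=C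
F5 | step 4 | siloxycyclopropane from F4: CH2 bridging C8 and C9 on the α face (cis to H5), OTBS on C8, but-3-enyl on C9, C1=C10 retained | COC(=O)[C@@H]1CCC=C2[C@H]1CC[C@@]3(O[Si](C)(C)C(C)(C)C)C[C@@]23CCC=C
F6 | step 9 | methyl (1S,5S,6R,8aR)-5-{3-[(diethoxyphosphoryl)oxy]but-3-en-1-yl}-1,5,6-trimethyl-1,2,3,5,6,7,8,8a-octahydronaphthalene-1-carboxylate | COC(=O)[C@@]1(C)CCC=C2[C@H]1CC[C@@H](C)[C@]2(C)CCC(=C)OP(=O)(OCC)OCC
F7 | step 9 | methyl (1S,5S,6R,8aR)-5-(but-3-yn-1-yl)-1,5,6-trimethyl-1,2,3,5,6,7,8,8a-octahydronaphthalene-1-carboxylate | COC(=O)[C@@]1(C)CCC=C2[C@H]1CC[C@@H](C)[C@]2(C)CCC#C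
F8 | step 9 | methyl (1S,5S,6R,8aR)-5-[(3E)-4-(dimethylalumanyl)-3-methylbut-3-en-1-yl]-1,5,6-trimethyl-1,2,3,5,6,7,8,8a-octahydronaphthalene-1-carboxylate | COC(=O)[C@@]1(C)CCC=C2[C@H]1CC[C@@H](C)[C@]2(C)CC/C(C)=C/[Al](C)C
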